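Count amounts as fractions of the starting material charged, with s the fraction still unreacted. The reagent is the limiting reagent, at 0.700 of the charge in the set-ups asked about and 0.320 of the charge in red.

| setting | violet | ochre | red | theta | gamma | alpha | eta |
|---|---|---|---|---|---|---|---|
| starting material | 0.27 M | 0.38 M | 0.59 M | 0.27 M | 0.27 M | 0.27 M | 0.27 M |
| reagent | 0.189 M | 0.189 M | 0.189 M | 0.189 M | 0.189 M | 0.189 M (fed, over 20.0 h) | 0.189 M |
| remark | run made earlier | run made earlier | run made earlier | a single well-mixed tank run continuously and read at steady state, 40 h in it on average | a closed flask charged with all of it at once and left for 40 h | all but reagent at the start; reagent goes in evenly over 20.0 h, the run ends at 40 h | one stirred flow tank at steady state, fed with the mixture as stated, mean residence time 200 h |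
| time |  |  |  |  | 40 h | 40 h |  |

| run | time / h | target / % | side product A / % |
|---|---|---|---|
| violet | 3.00 | 12.3 | 1.3 |
| violet | 8.00 | 28.0 | 2.3 |
| violet | 15.0 | 38.6 | 1.9 |
| violet | 25.0 | 45.1 | 2.7 |
| ochre | 6.00 | 18.3 | 0.6 |
| ochre | 12.0 | 27.0 | 0.8 |
| ochre | 20.0 | 30.9 | 1.1 |
| ochre | 25.0 | 32.0 | 1.2 |
| red | 3.00 | 8.0 | 1.0 |
| red | 8.00 | 16.1 | 1.3 |
| red | 15.0 | 17.2 | 0.5 |
| red | 25.0 | 18.0 | 1.4 |

(each reading ± 0.5 percentage points)

- percentages count the starting material that a species holds: one side product B counts as two
- the stated concentrations are those of everything mixed, before any reaction; amounts are the same in each set-up
- reactions considered so far: reagent + intermediate -> side product A; starting material + reagent -> intermediate; intermediate -> target; starting material + intermediate -> side product B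
- the feed brings no volume worth counting
- the earlier runs were made in a closed, stirred flask

1. the set-up with the highest share of target in all that became target or side product A or side product B, at the outlet or at the end ("none" if the first two lie within 2 percentage points) (theta / gamma / alpha / eta / none)
2. share of target in all that became target or side product A or side product B, at the outlet or at the end, theta
3. share of target in all that became target or side product A or side product B, at the outlet or at the end, gamma
4. share of target in all that became target or side product A or side product B, at the outlet or at the end, alpha
5. share of target in all that became target or side product A or side product B, at the outlet or at the end, eta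

Draw target in the red run. Its mean slope up to the first reading is 0.0267 h⁻¹, it bends by 8.00 h at 16.1%, and it runs into a level near 18.0% at 25.0 h.

Take that level as the red reagent having passed through the intermediate. Target then holds 18.0% and side product A 1.40%, a small correction. Each side product A took two reagent, so the remaining 0.112 of reagent went into side product B. Each such unit holds two starting material, so red ends at s = 0.581, with a mean of 0.791 between start and end.

Define the drain d, read here as 0.361: the intermediate lost to side product B per intermediate becoming target, at s of one in a charge of 0.27 M. Side product B counts double, so, with side product A left aside, the share of target is the inverse of one plus two times d times s.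

Now reckon, assuming the reagent is used through and dropping side product B's own draw on s. Then s ends near 0.300. Gamma, a closed flask, sweeps s down to that value with a mean of 0.650, which gives 68.0%. Eta, a tank, holds s at one value, which gives 82.2%. Place theta between them, since its residence time is 40 h against 200 h.

The forecast gives 70.5% for theta, 63.5% for gamma, 64.5% for alpha and 78% for eta, and names eta best, holding that “low starting material favours target”. My figures stand 4.5 percentage points higher for gamma and 4.2 points higher for eta.

The simulation gives 79.4% for eta, 72.6% for theta, 66.0% for gamma and 65.4% for alpha, so eta comes first.

    reagent + intermediate → side product A (k = 0.330 M⁻¹ h⁻¹)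
    starting material + reagent → intermediate (k = 0.630 M⁻¹ h⁻¹)
    intermediate → target (k = 0.640 h⁻¹)
    starting material + intermediate → side product B (k = 1.00 M⁻¹ h⁻¹)

Theta's tank stands at s = 41.7%, where d gives 76.8%, which is 4.2 points above its 72.6%, and side product A stands at 1.03% at that outlet.

The earlier runs and the new flask come from a simulation from invented constants, noise included.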